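The route rests on treating C4 of the third flavan unit as an aldehyde carbon. C4 is a diarylmethine carbon bonded to C4a of its own phloroglucinol-type A ring and to C8 of the terminal catechin. In one operation an acyclic 3-aryl-3-aryloxy-2-benzyloxypropanal closes the pyran C ring of unit three (C4–C4a bond; ring atoms O1, C2, C3, C4, C4a, C8a) by intramolecular Friedel–Crafts attack, and the resulting flavan-4-ol ionises and arylates catechin C8 with 4β selectivity. The precursor is an open-chain aryl ether whose C2 and C3 stereocentres come from an Evans glycolate aldol and an O-arylation with retention. A bromine-capped epicatechin dimer electrophile then adds units one and two.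

Key step: step 13

Remark on the chemistry: the secondary 3-hydroxyl groups of the natural flavan units are carried free throughout, on the assumption that they do not interfere with DDQ oxidation or with TMSOTf couplings at −78 °C.

Step 1
Reactants: 1 (−)-epicatechin
Product: 2 5,7,3',4'-tetra-O-benzyl-(−)-epicatechin
Conditions: BnBr (4.4 equiv), K2CO3, DMF, 0 °C to rt
Reagents that add atoms: benzyl bromide, BrCc1ccccc1
Why: Williamson etherification in which K2CO3 deprotonates only the four phenols, so the secondary 3-OH stays free and no stereocentre is touched.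

Step 2
Reactants: 2 5,7,3',4'-tetra-O-benzyl-(−)-epicatechin
Product: 3 5,7,3',4'-tetra-O-benzyl-4β-(2-ethoxyethoxy)-(−)-epicatechin
Conditions: DDQ (2 equiv), 2-ethoxyethanol (5 equiv), CH2Cl2, rt
Reagents that add atoms: 2-ethoxyethanol, CCOCCO
Why: DDQ benzylic oxidation (hydride abstraction at the alkoxy-activated C4) with trapping by the alcohol on the face anti to the 3-OH and the 2-aryl group, which should give the 3,4-trans (4β) ether.

Step 3
Reactants: 3 5,7,3',4'-tetra-O-benzyl-4β-(2-ethoxyethoxy)-(−)-epicatechin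
Product: 4 8-bromo-5,7,3',4'-tetra-O-benzyl-4β-(2-ethoxyethoxy)-(−)-epicatechin
Conditions: NBS (1.0 equiv), CH2Cl2, −15 °C
Reagents that add atoms: N-bromosuccinimide, O=C1CCC(=O)N1Br
Why: Electrophilic aromatic bromination at C8, the most nucleophilic position of a 5,7-dialkoxyflavan, which installs a cap that blocks self-condensation of the electrophile in later couplings.

Step 4
Reactants: 4 8-bromo-5,7,3',4'-tetra-O-benzyl-4β-(2-ethoxyethoxy)-(−)-epicatechin; 2 5,7,3',4'-tetra-O-benzyl-(−)-epicatechin (2 equiv)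
Product: 5 8-bromo-5,7,3',4'-tetra-O-benzylepicatechin-(4β→8)-5,7,3',4'-tetra-O-benzylepicatechin
Conditions: TMSOTf (0.2 equiv), CH2Cl2, −78 °C; Et3N quench
Reagents that add atoms: none
Why: Lewis-acid Friedel–Crafts alkylation (interflavan coupling) in which C8 of 2 attacks the ionised C4 of 4 on the β face, anti to the 3-OH and the 2-aryl group, setting the first 4β→8 bond.

Step 5
Reactants: 5 capped dimer
Product: 6 8-bromo-5,7,3',4'-tetra-O-benzylepicatechin-(4β→8)-5,7,3',4'-tetra-O-benzyl-4β-(2-ethoxyethoxy)epicatechin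
Conditions: DDQ (1.5 equiv), 2-ethoxyethanol (5 equiv), CH2Cl2, rt
Reagents that add atoms: 2-ethoxyethanol, CCOCCO
Why: DDQ benzylic oxidation at the only secondary benzylic C4–H (lower unit), the upper C4–H being tertiary, shielded and on a bromine-deactivated ring, with the alcohol adding trans to the 3-OH.

Step 6
Reactants: 7 (+)-catechin
Product: 8 5,7,3',4'-tetra-O-benzyl-(+)-catechin
Conditions: BnBr (4.4 equiv), K2CO3, DMF, 0 °C to rt
Reagents that add atoms: benzyl bromide, BrCc1ccccc1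
Why: Williamson etherification of the four phenols only, leaving the 3-OH and both stereocentres untouched.

Step 7
Reactants: 9 (S)-4-benzyl-3-[(benzyloxy)acetyl]oxazolidin-2-one; 10 3,4-bis(benzyloxy)benzaldehyde
Product: 13 (S)-4-benzyl-3-[(2S,3R)-2-(benzyloxy)-3-[3,4-bis(benzyloxy)phenyl]-3-hydroxypropanoyl]oxazolidin-2-one, via Z-boron enolate 11 (not isolated), via boron aldolate 12 (not isolated)
Conditions: Bu2BOTf, Et3N, CH2Cl2, −78 to 0 °C; then 10, −78 to 0 °C; H2O2, MeOH, pH 7 buffer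
Reagents that add atoms: none
Why: Evans syn glycolate aldol in which the Z-boron enolate reacts through a Zimmerman–Traxler chair on the face opposite the auxiliary benzyl group, setting the future C3 and C2 of unit three in the 2,3-syn relationship that becomes 2,3-cis in the ring.

Step 8
Reactants: 13 aldol adduct
Product: 14 (1R,2R)-2-(benzyloxy)-1-[3,4-bis(benzyloxy)phenyl]propane-1,3-diol
Conditions: LiBH4 (2 equiv), MeOH (2 equiv), THF, 0 °C
Reagents that add atoms: none
Why: Reductive cleavage of the N-acyl oxazolidinone by borohydride should give the 1,3-diol and release the auxiliary without touching either stereocentre.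

Step 9
Reactants: 14 diol
Product: 15 (1R,2R)-2-(benzyloxy)-1-[3,4-bis(benzyloxy)phenyl]-3-[(triisopropylsilyl)oxy]propan-1-ol
Conditions: TIPSCl (1.1 equiv), imidazole, DMF, 0 °C to rt
Reagents that add atoms: chlorotriisopropylsilane, CC(C)[Si](Cl)(C(C)C)C(C)C
Why: Selective silylation of the primary over the hindered secondary benzylic hydroxyl, with the bulky TIPS group chosen because it resists oxygen-to-oxygen migration under the basic coupling that follows.

Step 10
Reactants: 15 TIPS ether; 16 1,3-bis(benzyloxy)-5-bromobenzene (1.5 equiv)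
Product: 17 [(2R,3R)-2-(benzyloxy)-3-[3,4-bis(benzyloxy)phenyl]-3-[3,5-bis(benzyloxy)phenoxy]propoxy]triisopropylsilane
Conditions: [(allyl)PdCl]2 (2 mol %), RockPhos (6 mol %), Cs2CO3 (1.5 equiv), toluene, 90 °C
Reagents that add atoms: none
Why: Palladium-catalysed C–O cross-coupling (Buchwald–Hartwig etherification) of the secondary alcohol with the aryl bromide forms the future O1–C8a bond without breaking the carbinol C–O bond, so C2 keeps its configuration.

Step 11
Reactants: 17 silyl ether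
Product: 18 (2R,3R)-2-(benzyloxy)-3-[3,4-bis(benzyloxy)phenyl]-3-[3,5-bis(benzyloxy)phenoxy]propan-1-ol
Conditions: TBAF (1.2 equiv), THF, 0 °C to rt
Reagents that add atoms: none
Why: Fluoride-induced desilylation, to which the benzyl and aryl ethers are inert.

Step 12
Reactants: 18 primary alcohol
Product: 19 (2S,3R)-2-(benzyloxy)-3-[3,4-bis(benzyloxy)phenyl]-3-[3,5-bis(benzyloxy)phenoxy]propanal
Conditions: Dess–Martin periodinane (1.3 equiv), NaHCO3, CH2Cl2, 0 °C; used crude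
Reagents that add atoms: none
Why: Dess–Martin oxidation under buffered, non-basic conditions should avoid β-elimination of the aryloxy group and epimerisation at the α-carbon.

Step 13
Reactants: 19 aldehyde; 8 5,7,3',4'-tetra-O-benzyl-(+)-catechin (3 equiv)
Product: 22 3,5,7,3',4'-penta-O-benzylepicatechin-(4β→8)-5,7,3',4'-tetra-O-benzylcatechin, via flavan-4-ol 20 (not isolated), via benzylic cation 21 (not isolated)
Conditions: TMSOTf (0.3 equiv), 4 Å MS, CH2Cl2, −78 to −40 °C, slow addition of 19; Et3N quench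
Reagents that add atoms: none
Why: TMSOTf activates the aldehyde carbon (future C4), which is attacked by the ortho carbon (future C4a) of the tethered 3,5-bis(benzyloxy)phenyl ether in a 6-exo-trig Friedel–Crafts hydroxyalkylation that closes the pyran C ring of unit three and should give flavan-4-ol 20. Under the same acid 20 loses its C4 oxygen as water, taken up by the sieves, to give the 5,7-dialkoxy-stabilised cation 21, the classical flavan-3,4-diol electrophile, which alkylates C8 of 8; the closest known reaction types are the one-pot double Friedel–Crafts condensation of an aldehyde with two electron-rich arenes and the Lewis-acid coupling of 4-oxygenated flavan-3-ols with flavan-3-ol nucleophiles. C2 and C3 are carried unchanged from the aldol and the O-arylation, and C4 is set when 8 attacks the planar cation on the β face, anti to the axial 3-OBn group and opposite the 2-aryl group, giving the 3,4-trans (4β) bond. Regioselectivity of the ring closure is secured by the O1 tether, which reaches only the two equivalent ortho positions of the symmetrical ring, whereas closure onto ring B would need a strained indane and a far poorer nucleophile. Attack at C8 over C6 of 8 is the known preference of 5,7-di-O-benzylflavans, and slow addition of 19 to excess 8 keeps 21 from alkylating product 22.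

Step 14
Reactants: 6 dimeric electrophile; 22 protected lower dimer (1.2 equiv)
Product: 23 8-bromo-5,7,3',4'-tetra-O-benzylepicatechin-(4β→8)-5,7,3',4'-tetra-O-benzylepicatechin-(4β→8)-3,5,7,3',4'-penta-O-benzylepicatechin-(4β→8)-5,7,3',4'-tetra-O-benzylcatechin
Conditions: TMSOTf (0.2 equiv), CH2Cl2, −78 °C; Et3N quench
Reagents that add atoms: none
Why: Friedel–Crafts interflavan coupling in which the free C8 of the epicatechin unit of 22 attacks the ionised C4 of 6 anti to its 3-OH, giving the third 4β→8 bond, while the bromine cap allows near-equimolar partners.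

Step 15
Reactants: 23 protected tetramer
Product: 24 epicatechin-(4β→8)-epicatechin-(4β→8)-epicatechin-(4β→8)-catechin (the target)
Conditions: H2 (1 atm), Pd(OH)2/C, NaOAc (1.5 equiv), THF/MeOH/H2O, rt
Reagents that add atoms: none
Why: Hydrogenolysis of the seventeen benzyl ethers together with hydrodebromination of the C8–Br cap under buffered neutral conditions should leave the acid-labile interflavan bonds and all stereocentres intact.

Compound list

1 | (−)-epicatechin | Oc1cc(O)c2c(c1)O[C@H](c1ccc(O)c(O)c1)[C@H](O)C2 | starting material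
2 | 5,7,3',4'-tetra-O-benzyl-(−)-epicatechin | O(Cc3ccccc3)c1cc(OCc3ccccc3)c2c(c1)O[C@H](c1ccc(OCc3ccccc3)c(OCc3ccccc3)c1)[C@H](O)C2 | intermediate
3 | 5,7,3',4'-tetra-O-benzyl-4β-(2-ethoxyethoxy)-(−)-epicatechin (2,3-cis-3,4-trans) | O(Cc3ccccc3)c1cc(OCc3ccccc3)c2c(c1)O[C@H](c1ccc(OCc3ccccc3)c(OCc3ccccc3)c1)[C@H](O)[C@H]2OCCOCC | intermediate
4 | 8-bromo-5,7,3',4'-tetra-O-benzyl-4β-(2-ethoxyethoxy)-(−)-epicatechin | O(Cc3ccccc3)c1cc(OCc3ccccc3)c2c(c1Br)O[C@H](c1ccc(OCc3ccccc3)c(OCc3ccccc3)c1)[C@H](O)[C@H]2OCCOCC | intermediate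
5 | 8-bromo-5,7,3',4'-tetra-O-benzylepicatechin-(4β→8)-5,7,3',4'-tetra-O-benzylepicatechin | O(Cc3ccccc3)c1cc(OCc3ccccc3)c2c(c1Br)O[C@H](c1ccc(OCc3ccccc3)c(OCc3ccccc3)c1)[C@H](O)[C@H]2c1c(OCc3ccccc3)cc(OCc3ccccc3)c2c1O[C@H](c1ccc(OCc3ccccc3)c(OCc3ccccc3)c1)[C@H](O)C2 | intermediate
6 | 8-bromo-5,7,3',4'-tetra-O-benzylepicatechin-(4β→8)-5,7,3',4'-tetra-O-benzyl-4β-(2-ethoxyethoxy)epicatechin | O(Cc3ccccc3)c1cc(OCc3ccccc3)c2c(c1Br)O[C@H](c1ccc(OCc3ccccc3)c(OCc3ccccc3)c1)[C@H](O)[C@H]2c1c(OCc3ccccc3)cc(OCc3ccccc3)c2c1O[C@H](c1ccc(OCc3ccccc3)c(OCc3ccccc3)c1)[C@H](O)[C@H]2OCCOCC | intermediate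
7 | (+)-catechin | Oc1cc(O)c2c(c1)O[C@H](c1ccc(O)c(O)c1)[C@@H](O)C2 | starting material
8 | 5,7,3',4'-tetra-O-benzyl-(+)-catechin | O(Cc3ccccc3)c1cc(OCc3ccccc3)c2c(c1)O[C@H](c1ccc(OCc3ccccc3)c(OCc3ccccc3)c1)[C@@H](O)C2 | intermediate
9 | (S)-4-benzyl-3-[(benzyloxy)acetyl]oxazolidin-2-one | O=C(COCc1ccccc1)N1C(=O)OC[C@@H]1Cc1ccccc1 | starting material
10 | 3,4-bis(benzyloxy)benzaldehyde | O=Cc1ccc(OCc2ccccc2)c(OCc2ccccc2)c1 | starting material
11 | (Z)-dibutylboron enolate of 9 | CCCCB(CCCC)O/C(=C\OCc1ccccc1)N1C(=O)OC[C@@H]1Cc1ccccc1 | intermediate (not isolated)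
12 | O-dibutylboryl aldolate of 13 | O=C([C@@H](OCc1ccccc1)[C@H](OB(CCCC)CCCC)c1ccc(OCc2ccccc2)c(OCc2ccccc2)c1)N1C(=O)OC[C@@H]1Cc1ccccc1 | intermediate (not isolated)
13 | (S)-4-benzyl-3-[(2S,3R)-2-(benzyloxy)-3-[3,4-bis(benzyloxy)phenyl]-3-hydroxypropanoyl]oxazolidin-2-one | O=C([C@@H](OCc1ccccc1)[C@H](O)c1ccc(OCc2ccccc2)c(OCc2ccccc2)c1)N1C(=O)OC[C@@H]1Cc1ccccc1 | intermediate
14 | (1R,2R)-2-(benzyloxy)-1-[3,4-bis(benzyloxy)phenyl]propane-1,3-diol | OC[C@@H](OCc1ccccc1)[C@H](O)c1ccc(OCc2ccccc2)c(OCc2ccccc2)c1 | intermediate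
15 | (1R,2R)-2-(benzyloxy)-1-[3,4-bis(benzyloxy)phenyl]-3-[(triisopropylsilyl)oxy]propan-1-ol | CC(C)[Si](C(C)C)(C(C)C)OC[C@@H](OCc1ccccc1)[C@H](O)c1ccc(OCc2ccccc2)c(OCc2ccccc2)c1 | intermediate
16 | 1,3-bis(benzyloxy)-5-bromobenzene | Brc1cc(OCc2ccccc2)cc(OCc2ccccc2)c1 | starting material
17 | [(2R,3R)-2-(benzyloxy)-3-[3,4-bis(benzyloxy)phenyl]-3-[3,5-bis(benzyloxy)phenoxy]propoxy]triisopropylsilane | CC(C)[Si](C(C)C)(C(C)C)OC[C@@H](OCc1ccccc1)[C@H](Oc1cc(OCc2ccccc2)cc(OCc2ccccc2)c1)c1ccc(OCc2ccccc2)c(OCc2ccccc2)c1 | intermediate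
18 | (2R,3R)-2-(benzyloxy)-3-[3,4-bis(benzyloxy)phenyl]-3-[3,5-bis(benzyloxy)phenoxy]propan-1-ol | OC[C@@H](OCc1ccccc1)[C@H](Oc1cc(OCc2ccccc2)cc(OCc2ccccc2)c1)c1ccc(OCc2ccccc2)c(OCc2ccccc2)c1 | intermediate
19 | (2S,3R)-2-(benzyloxy)-3-[3,4-bis(benzyloxy)phenyl]-3-[3,5-bis(benzyloxy)phenoxy]propanal | O=C[C@@H](OCc1ccccc1)[C@H](Oc1cc(OCc2ccccc2)cc(OCc2ccccc2)c1)c1ccc(OCc2ccccc2)c(OCc2ccccc2)c1 | intermediate
20 | 3,5,7,3',4'-penta-O-benzyl-4-hydroxyepicatechin (2,3-cis flavan-3,4-diol 3-benzyl ether, both C4 epimers) | c1c(OCc3ccccc3)cc(OCc3ccccc3)c2c1O[C@H](c1ccc(OCc3ccccc3)c(OCc3ccccc3)c1)[C@H](OCc3ccccc3)C2O | intermediate (not isolated)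
21 | C4 benzylic cation derived from 20 | c1c(OCc3ccccc3)cc(OCc3ccccc3)c2c1O[C@H](c1ccc(OCc3ccccc3)c(OCc3ccccc3)c1)[C@H](OCc3ccccc3)[CH+]2 | intermediate (not isolated)
22 | 3,5,7,3',4'-penta-O-benzylepicatechin-(4β→8)-5,7,3',4'-tetra-O-benzylcatechin | c1c(OCc3ccccc3)cc(OCc3ccccc3)c2c1O[C@H](c1ccc(OCc3ccccc3)c(OCc3ccccc3)c1)[C@H](OCc3ccccc3)[C@H]2c1c(OCc3ccccc3)cc(OCc3ccccc3)c2c1O[C@H](c1ccc(OCc3ccccc3)c(OCc3ccccc3)c1)[C@@H](O)C2 | intermediate
23 | 8-bromo-5,7,3',4'-tetra-O-benzylepicatechin-(4β→8)-5,7,3',4'-tetra-O-benzylepicatechin-(4β→8)-3,5,7,3',4'-penta-O-benzylepicatechin-(4β→8)-5,7,3',4'-tetra-O-benzylcatechin | O(Cc3ccccc3)c1cc(OCc3ccccc3)c2c(c1Br)O[C@H](c1ccc(OCc3ccccc3)c(OCc3ccccc3)c1)[C@H](O)[C@H]2c1c(OCc3ccccc3)cc(OCc3ccccc3)c2c1O[C@H](c1ccc(OCc3ccccc3)c(OCc3ccccc3)c1)[C@H](O)[C@H]2c1c(OCc3ccccc3)cc(OCc3ccccc3)c2c1O[C@H](c1ccc(OCc3ccccc3)c(OCc3ccccc3)c1)[C@H](OCc3ccccc3)[C@H]2c1c(OCc3ccccc3)cc(OCc3ccccc3)c2c1O[C@H](c1ccc(OCc3ccccc3)c(OCc3ccccc3)c1)[C@@H](O)C2 | intermediate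
24 | epicatechin-(4β→8)-epicatechin-(4β→8)-epicatechin-(4β→8)-catechin, the target tetramer | Oc1cc(O)c2c(c1)O[C@H](c1ccc(O)c(O)c1)[C@H](O)[C@H]2c1c(O)cc(O)c2c1O[C@H](c1ccc(O)c(O)c1)[C@H](O)[C@H]2c1c(O)cc(O)c2c1O[C@H](c1ccc(O)c(O)c1)[C@H](O)[C@H]2c1c(O)cc(O)c2c1O[C@H](c1ccc(O)c(O)c1)[C@@H](O)C2 | target

Total step count: 15. Longest linear sequence: 9 steps (steps 7 to 15).

Steps most likely to fail

Step 13 (key step). The acyclic benzylic aryl ether may ionise, or the aldehyde may lose the aryloxide by β-elimination, before the ring closes. Intermolecular capture of the activated aldehyde by 8 may also outrun cyclisation and erode control at C4. The fallback sets out from 8 and 19 and comes back at 22. Bromination of 8 (NBS, CH2Cl2, −15 °C) should give 8-bromo-5,7,3',4'-tetra-O-benzylcatechin F1. Bromine–lithium exchange (n-BuLi, 2.2 equiv, THF, −78 °C) and addition of the aryllithium to aldehyde 19 should give the C4 carbinol F2 (both C4 epimers), with the C4–C8 bond already in place. Catalytic BF3·OEt2 in CH2Cl2 at −78 °C then ionises this doubly activated benzylic alcohol under much milder acid than the aldehyde needs. The tethered 3,5-bis(benzyloxy)phenyl ether closes ring C by intramolecular Friedel–Crafts alkylation to 22, expected with the catechin unit trans to the 3-OBn group.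

Step 10. β-Hydride elimination from the palladium alkoxide of the secondary benzylic alcohol may give the aryl ketone and reduced arene, and the hindered alkoxide may couple slowly. The fallback sets out from 15 and comes back at 17. Dess–Martin oxidation should give aryl ketone F3. Chelation-controlled reduction with Zn(BH4)2 (Et2O, −20 °C) should give the 1,2-anti alcohol F4. Mitsunobu etherification with 3,5-bis(benzyloxy)phenol (PPh3, DIAD, toluene, 0 °C) then forms the O1–C2 bond with inversion and so should give 17.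

Step 5. Hydride abstraction may also occur at the tertiary diarylmethine C4–H of the upper unit or at benzyl ether methylenes, leading to over-oxidation. The fallback sets out from 22 and 4 and comes back at 23, bypassing 5 and 6. TMSOTf coupling of 22 with monomeric electrophile 4 (CH2Cl2, −78 °C) should give the capped trimer F5. Bromine–lithium exchange with excess n-BuLi (THF, −78 °C) and a MeOH quench should give the free-C8 trimer F6. A second TMSOTf coupling with 4 should then give 23.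

Further compounds

F1 | step 13 | 8-bromo-5,7,3',4'-tetra-O-benzyl-(+)-catechin | O(Cc3ccccc3)c1cc(OCc3ccccc3)c2c(c1Br)O[C@H](c1ccc(OCc3ccccc3)c(OCc3ccccc3)c1)[C@@H](O)C2
F2 | step 13 | (2R,3R)-2-(benzyloxy)-3-[3,4-bis(benzyloxy)phenyl]-3-[3,5-bis(benzyloxy)phenoxy]-1-(5,7,3',4'-tetra-O-benzylcatechin-8-yl)propan-1-ol (both C1 epimers) | OC([C@@H](OCc1ccccc1)[C@H](Oc1cc(OCc2ccccc2)cc(OCc2ccccc2)c1)c1ccc(OCc2ccccc2)c(OCc2ccccc2)c1)c1c(OCc3ccccc3)cc(OCc3ccccc3)c2c1O[C@H](c1ccc(OCc3ccccc3)c(OCc3ccccc3)c1)[C@@H](O)C2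
F3 | step 10 | (R)-2-(benzyloxy)-1-[3,4-bis(benzyloxy)phenyl]-3-[(triisopropylsilyl)oxy]propan-1-one | CC(C)[Si](C(C)C)(C(C)C)OC[C@@H](OCc1ccccc1)C(=O)c1ccc(OCc2ccccc2)c(OCc2ccccc2)c1
F4 | step 10 | (1S,2R)-2-(benzyloxy)-1-[3,4-bis(benzyloxy)phenyl]-3-[(triisopropylsilyl)oxy]propan-1-ol | CC(C)[Si](C(C)C)(C(C)C)OC[C@@H](OCc1ccccc1)[C@@H](O)c1ccc(OCc2ccccc2)c(OCc2ccccc2)c1
F5 | step 5 | 8-bromo-5,7,3',4'-tetra-O-benzylepicatechin-(4β→8)-3,5,7,3',4'-penta-O-benzylepicatechin-(4β→8)-5,7,3',4'-tetra-O-benzylcatechin | O(Cc3ccccc3)c1cc(OCc3ccccc3)c2c(c1Br)O[C@H](c1ccc(OCc3ccccc3)c(OCc3ccccc3)c1)[C@H](O)[C@H]2c1c(OCc3ccccc3)cc(OCc3ccccc3)c2c1O[C@H](c1ccc(OCc3ccccc3)c(OCc3ccccc3)c1)[C@H](OCc3ccccc3)[C@H]2c1c(OCc3ccccc3)cc(OCc3ccccc3)c2c1O[C@H](c1ccc(OCc3ccccc3)c(OCc3ccccc3)c1)[C@@H](O)C2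
F6 | step 5 | 5,7,3',4'-tetra-O-benzylepicatechin-(4β→8)-3,5,7,3',4'-penta-O-benzylepicatechin-(4β→8)-5,7,3',4'-tetra-O-benzylcatechin | O(Cc3ccccc3)c1cc(OCc3ccccc3)c2c(c1)O[C@H](c1ccc(OCc3ccccc3)c(OCc3ccccc3)c1)[C@H](O)[C@H]2c1c(OCc3ccccc3)cc(OCc3ccccc3)c2c1O[C@H](c1ccc(OCc3ccccc3)c(OCc3ccccc3)c1)[C@H](OCc3ccccc3)[C@H]2c1c(OCc3ccccc3)cc(OCc3ccccc3)c2c1O[C@H](c1ccc(OCc3ccccc3)c(OCc3ccccc3)c1)[C@@H](O)C2
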